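4 questions stand here, and you can answer them with one number per flask.

the same everywhere: electrophile 0.10 M (fed, over 6.0 s); gas 5.3 mM (held)

| charge | nucleophile | remark | time |
|---|---|---|---|
| south-west | 0.091 M | run made earlier; the fed solution adds 1.0 times the starting volume |  |
| north-east | 0.38 M | run made earlier; the fed solution adds 1.0 times the starting volume |  |
| noon | 0.120 M | the fed solution adds 1.0 times the starting volume | 2.0 min |
| dawn | 0.480 M | the fed solution adds 1.0 times the starting volume | 2.0 min |
| spring | 0.240 M | the fed solution adds 1.0 times the starting volume | 2.0 min |

- south-west (time / s: electrophile / %, product / %): 10.0: 96.1, 3.8; 15.0: 94.0, 6.2; 30.0: 87.1, 11.9; 40.0: 84.4, 16.3; 60.0: 79.7, 20.6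
- north-east (time / s: electrophile / %, product / %): 10.0: 84.9, 16.2; 15.0: 76.4, 23.5; 30.0: 57.2, 42.2; 60.0: 34.9, 64.5

(readings scatter by 0.5 percentage points)

1. part of the electrophile that has reacted at the end, noon
2. part of the electrophile that has reacted at the end, dawn
3. part of the electrophile that has reacted at the end, spring
4. what raising the concentration of nucleophile from its lowest to its highest value here does to the part of the electrophile that has reacted (changes below 5 percentage points count as none) (it falls / no change / it rises)

- charges are per starting volume, the dose included; the dosed solution carries all of it
- the analysis behind the earlier runs scatters by 0.5 percentage points, standard deviation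
- at the start none of the gas is in solution

1. Work with a, the fraction of the electrophile charge left, and r, the nucleophile charge over the electrophile charge. Suppose one nucleophile goes per electrophile. Then ln((r − 1 + a)/(r·a)) = (r − 1)·N, or a = (r − 1)/(r·exp((r − 1)·N) − 1).

2. N is the second-order Damköhler number: rate constant times diluted electrophile times time. It says how many times the clock has passed the half-time of an equal-charge flask, and such a flask leaves 1/(1 + N). The electrophile charge, feed and gas are the same in every flask here, so r and time are what differ.

3. At 60.0 s, the north-east run has r = 3.80 and gives 0.309. At 60.0 s, the south-west run has r = 0.910 and gives 0.283.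

4. Is one number enough? Not quite. North-east's number put into the south-west run leaves 78.3 %, a gap of 1.4 percentage points from the reading, against a scatter of 0.5 points. In the north-east run, N at 60.0 s is twice its value at 30.0 s.

5. So I average the two and carry this on in proportion to time: the exposure number 0.592 at 2.0 min. With 1.20 equivalents, I reckon noon at 43.0 % reacted. I reckon spring at 68.9 % and dawn at 91.5 %. By this reckoning, the part reacted rises by 48 points from noon to dawn.

6. The forecast gives 42 %, 67 % and 90 %, each a little under mine, and says it rises. Its grounds include this: “This drift suggests the slowly dissolving gas suppresses the reaction modestly”.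

    electrophile + nucleophile → acid set free + product (k = 0.120 L mol⁻¹ s⁻¹)
    nucleophile + acid set free ⇌ protonated nucleophile, settled at all times (K = 970 L mol⁻¹)
    acid set free + free base ⇌ salt of the base (K = 1.20 × 10⁵ L mol⁻¹, k = 0.340 L mol⁻¹ s⁻¹)
    gas ⇌ free base, rate k4*(csat - [free base]) (kL = 0.170 s⁻¹)

Noon gives 39.6 %, spring 66.3 % and dawn 91.4 %. As for the part reacted from the lowest nucleophile to the highest, it rises, by 52 points, and the forecast stands. Read back, N is 0.518 at noon and 0.591 at dawn. The neighbour of noon, with 0.072 M of nucleophile, reckons to 28.2 % reacted with N, and it gives 25.5 %. Its own N reads 0.509. In that neighbour, the nucleophile no longer unbound, counted against the charges, is twice the product made, and protonated nucleophile stands at 0.0116 M.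

The earlier runs and the new flask are calculated from invented constants, noise included.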